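**Plan**

Numbering used throughout (target): C1 = CH–O‑tigloyl, C2 = CH2, C3 = CH–O‑isovaleryl, C4 = CMe2, C5 = cyclobutane CH on C4, C6 = cyclobutane CH on the C7 ketone, C8=C9(Me) = enone, C10 = cyclobutane CH on C9, C11 = cyclobutane C(Me) on C1.
Cuts, last to first: C8=C9 (intramolecular Horner–Wadsworth–Emmons); C6–C11 (Wolff ring contraction of a cyclopentanone in which C7 is still bonded to C11, a temporary ring); C2–C3 and C4–C5 in one event (isobutyraldehyde = C3–C4 annulated onto a cyclopentenone); C11–C1 and C10–C9 (conjugate addition/aldol).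
Enabling feature: the oxygen on C3 is 1,3 to the oxygen on C1 and 1,5 to the C7 carbonyl, and C4 and C11 are quaternary; the C3–C4 unit can therefore be a donor at C4 (towards C5, β to C7=O) and a non‑enolisable acceptor at C3 (towards C2, the only enolisable carbon of a C1 acetyl group).
Forward order of rings: cyclopentenone (C5, C6, C7, C11, C10) → seven‑membered ring across C5/C11 (bicyclo[4.2.1]nonane) → cyclobutane by extrusion of C7 from the five‑membered ring (bicyclo[4.1.1]octane) → cyclohexenone across C6/C10.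
Stereochemistry: the silyloxy centre of commercial (R)‑4‑silyloxycyclopentenone places the vinyl group on C10; C10 sets C11 (aldol) and C5 (Michael addition); the bicyclic frame sets C3 (exo borylation), C3 sets C1 (anti Tishchenko reduction), and C6 is fixed in the last ring closure.

Key step: step 5

Assumption: the target SMILES is read as the (1R,3R,5S,6R,10R,11R) isomer in the numbering above, with an (E)‑2‑methylbut‑2‑enoate on O1 and a 3‑methylbutanoate on O3; 1 is taken as a commercial enantiopure building block.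

**Route**

Step 1
Reactants: 1 (4R)-4-[(tert-butyldimethylsilyl)oxy]cyclopent-2-en-1-one
Product: 2 (4R)-4-[(tert-butyldimethylsilyl)oxy]-2-iodocyclopent-2-en-1-one
Conditions: I2 (1.5 equiv), pyridine/CH2Cl2 (1:1), 0 °C → rt
Reagents that add atoms: iodine, II
Why: α‑iodination of the enone by the pyridine‑mediated addition–iodination–elimination sequence (Morita–Baylis–Hillman‑type α‑halogenation) should place iodine on the α‑carbon without touching the silyloxy stereocentre.

Step 2
Reactants: 2 (4R)-4-[(tert-butyldimethylsilyl)oxy]-2-iodocyclopent-2-en-1-one; 3 tetramethylstannane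
Product: 4 (4R)-4-[(tert-butyldimethylsilyl)oxy]-2-methylcyclopent-2-en-1-one
Conditions: Me4Sn (1.5 equiv), Pd2(dba)3 (2.5 mol%), AsPh3 (10 mol%), CuI (10 mol%), NMP, 60 °C
Reagents that add atoms: tetramethylstannane (3), C[Sn](C)(C)C
Why: Stille coupling, in which oxidative addition of the electron‑poor vinyl iodide to zerovalent palladium and methyl transfer from tin should give the 2‑methyl enone under neutral conditions that avoid β‑elimination of the silyloxy group; no stereocentre is formed.

Step 3
Reactants: 4 (4R)-4-[(tert-butyldimethylsilyl)oxy]-2-methylcyclopent-2-en-1-one; 5 vinylmagnesium bromide; 6 acetaldehyde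
Product: 8 (2S,3R,4R)-4-[(tert-butyldimethylsilyl)oxy]-3-ethenyl-2-(1-hydroxyethyl)-2-methylcyclopentan-1-one (both carbinol epimers), via magnesium enolate 7 (not isolated)
Conditions: CH2=CHMgBr (1.5 equiv), CuBr·SMe2 (0.2 equiv), THF, −78 → −40 °C; then CH3CHO (3 equiv), −78 °C; aqueous NH4Cl
Reagents that add atoms: vinylmagnesium bromide (5), C=C[Mg]Br; acetaldehyde (6), CC=O
Why: copper‑catalysed conjugate addition with aldol trapping (three‑component coupling), in which the vinyl group should add anti to the neighbouring silyloxy group (future C10) and the regiospecifically formed tetrasubstituted enolate 7 should add to acetaldehyde anti to the new vinyl group, fixing the quaternary centre (future C11, methyl cis to vinyl); the carbinol centre is uncontrolled and is erased in step 4.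

Step 4
Reactants: 8 (2S,3R,4R)-4-[(tert-butyldimethylsilyl)oxy]-3-ethenyl-2-(1-hydroxyethyl)-2-methylcyclopentan-1-one
Product: 10 (4S,5S)-5-acetyl-4-ethenyl-5-methylcyclopent-2-en-1-one, via silyloxy diketone 9 (not isolated)
Conditions: Dess–Martin periodinane (1.5 equiv), NaHCO3, CH2Cl2, rt; aqueous Na2S2O3 wash; crude 9 with DBU (1.2 equiv), CH2Cl2, 0 °C
Reagents that add atoms: none
Why: Dess–Martin oxidation turns the uncontrolled carbinol into the acetyl group (C1/C2), and the β‑silyloxy ketone 9 should then lose silanol by E1cB elimination to unveil the cyclopentenone whose β‑carbon is the future C5; the quaternary centre cannot epimerise and the mild base at 0 °C should leave C10 intact.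

Step 5
Reactants: 10 (4S,5S)-5-acetyl-4-ethenyl-5-methylcyclopent-2-en-1-one; 11 2-methylpropanal
Product: 14 (1R,6R,9S)-9-ethenyl-1,5,5-trimethylbicyclo[4.2.1]non-3-ene-2,8-dione, via keto aldehyde 12 (not isolated), via aldol 13 (not isolated)
Conditions: 2-methylpropanal (5 equiv), pyrrolidine (0.3 equiv), PhCO2H (0.3 equiv), toluene, 60 °C, then reflux with water removal (Dean–Stark)
Reagents that add atoms: 2-methylpropanal (11), CC(C)C=O
Why: Proposed new method: the enamine formed from pyrrolidine and 11 (C4 as donor) should add to the β‑carbon of enone 10 (C5) and, after hydrolysis, leave keto aldehyde 12, whose aldehyde carbon C3 has no α‑hydrogen and can only accept; the C11 acetyl group, enolisable only at C2, then closes the ring by aldol addition at C3 (13), and amine‑catalysed dehydration gives enone 14, so that C4–C5 and C2–C3 arise in one operation. The closest known reaction type is the Robinson‑type annulation of isobutyraldehyde with methyl vinyl ketone (Michael addition/aldol condensation to 4,4‑dimethylcyclohex‑2‑enone); here the donor ketone and the acceptor carbonyl are separate groups held 1,3‑cis on a cyclopentanone, which turns the [4+2] into a [5+2] annulation. The Michael step is intermolecular, and the ring closure is a 7‑(enolexo)‑exo‑trig aldol that bridges C5 and C11 of the five‑membered ring (bicyclo[4.2.1]nonane). The only new stereocentre, C5, is set by the vinyl group on the adjacent C10, anti to which the enamine adds; this is the face that carries the acetyl group on C11, as the bridging aldol requires. The step needs chemoselectivity among three carbonyl groups, which the quaternary C4 and C11 secure (one acceptor aldehyde, one enolisable methyl, and every other intramolecular aldol would form a four‑membered ring), and it needs site selectivity in the Michael step, which is given because 10 has a single enone.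

Step 6
Reactants: 14 (1R,6R,9S)-9-ethenyl-1,5,5-trimethylbicyclo[4.2.1]non-3-ene-2,8-dione
Product: 16 (1R,4R,6R,9S)-9-ethenyl-4-hydroxy-1,5,5-trimethylbicyclo[4.2.1]nonane-2,8-dione, via boronate 15 (not isolated)
Conditions: B2pin2 (1.1 equiv), CuCl (5 mol%), DPEphos (5 mol%), NaOtBu (5 mol%), MeOH (2 equiv), THF, rt; then 30% H2O2, aqueous KH2PO4/K2HPO4 buffer (pH 7), 0 °C
Reagents that add atoms: bis(pinacolato)diboron, CC1(C)OB(OC1(C)C)B1OC(C)(C)C(C)(C)O1 (boron of 15 only); hydrogen peroxide, OO (hydroxyl oxygen of 16)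
Why: copper‑catalysed conjugate borylation and oxidation, in which the copper boryl species should deliver boron to C3 from the face of the seven‑membered ring that looks towards the one‑carbon bridge (C10–H) and away from the two‑carbon keto bridge (C6–C7), and oxidation of the C–B bond with retention gives the C3 alcohol on that face, while the saturated ketone and the vinyl group stay untouched.

Step 7
Reactants: 16 (1R,4R,6R,9S)-9-ethenyl-4-hydroxy-1,5,5-trimethylbicyclo[4.2.1]nonane-2,8-dione; 17 3-methylbutanal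
Product: 19 (1S,2R,4R,6R,9S)-9-ethenyl-2-hydroxy-1,5,5-trimethyl-8-oxobicyclo[4.2.1]nonan-4-yl 3-methylbutanoate (ring locants as in 14), via hemiacetal 18 (not isolated)
Conditions: 3-methylbutanal (1.5 equiv), SmI2 (0.3 equiv, premixed with the aldehyde), THF, −10 °C
Reagents that add atoms: 3-methylbutanal (17), CC(C)CC=O
Why: Evans–Tishchenko reduction, in which the C3 alkoxide adds to 17 and the samarium‑bound hemiacetal 18 delivers its hydride through a six‑membered transition state to the C1 ketone from the side of O3, so that the new C1–O bond is anti to C3–O and the isovalerate is installed on O3 in the same event; the C7 ketone is out of reach of O3, and a near‑stoichiometric amount of aldehyde should suppress a second hydride transfer from O1.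

Step 8
Reactants: 19 (1S,2R,4R,6R,9S)-9-ethenyl-2-hydroxy-1,5,5-trimethyl-8-oxobicyclo[4.2.1]nonan-4-yl 3-methylbutanoate; 20 (2E)-2-methylbut-2-enoyl chloride
Product: 21 (1S,2R,4R,6R,9S)-9-ethenyl-1,5,5-trimethyl-4-[(3-methylbutanoyl)oxy]-8-oxobicyclo[4.2.1]nonan-2-yl (2E)-2-methylbut-2-enoate (ring locants as in 14)
Conditions: (2E)-2-methylbut-2-enoyl chloride (2 equiv), pyridine (5 equiv), DMAP (0.3 equiv), CH2Cl2, 0 → 35 °C
Reagents that add atoms: (2E)-2-methylbut-2-enoyl chloride (20), C/C=C(\C)C(Cl)=O
Why: DMAP‑catalysed acylation of the hindered secondary C1 alcohol in pyridine (a weak base, which avoids deconjugation of the acid chloride through a vinylketene) should give the tiglate with its E geometry intact; no stereocentre is formed.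

Step 9
Reactants: 21 (1S,2R,4R,6R,9S)-9-ethenyl-1,5,5-trimethyl-4-[(3-methylbutanoyl)oxy]-8-oxobicyclo[4.2.1]nonan-2-yl (2E)-2-methylbut-2-enoate
Product: 23 (1S,2R,4R,6R,9S)-7-diazo-9-ethenyl-1,5,5-trimethyl-4-[(3-methylbutanoyl)oxy]-8-oxobicyclo[4.2.1]nonan-2-yl (2E)-2-methylbut-2-enoate (ring locants as in 14), via trifluoroacetyl ketone 22 (not isolated)
Conditions: LiN(SiMe3)2 (1.1 equiv), THF, −78 °C; CF3CO2CH2CF3 (1.3 equiv); then MsN3 (1.5 equiv), Et3N (1.5 equiv), H2O (1 equiv), MeCN, rt
Reagents that add atoms: 2,2,2-trifluoroethyl trifluoroacetate, O=C(OCC(F)(F)F)C(F)(F)F (trifluoroacetyl group of 22 only); methanesulfonyl azide, CS(=O)(=O)N=[N+]=[N-] (the two diazo nitrogens)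
Why: deacylative (Regitz‑type) diazo transfer, in which C6 is the only enolisable position of the only ketone (C11 is quaternary), so that kinetic enolisation and trifluoroacetylation give 22, whose activated carbon should take up the diazo group from the sulfonyl azide with loss of the trifluoroacetyl group as the sulfonamide; both esters are less acidic than the ketone and should survive.

Step 10
Reactants: 23 (1S,2R,4R,6R,9S)-7-diazo-9-ethenyl-1,5,5-trimethyl-4-[(3-methylbutanoyl)oxy]-8-oxobicyclo[4.2.1]nonan-2-yl (2E)-2-methylbut-2-enoate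
Product: 25 (1R,2R,4R,6S,8S)-8-ethenyl-1,5,5-trimethyl-4-[(3-methylbutanoyl)oxy]-2-{[(2E)-2-methylbut-2-enoyl]oxy}bicyclo[4.1.1]octane-7-carboxylic acid (both C-7 epimers), via ketene 24 (not isolated)
Conditions: hν (medium-pressure Hg lamp, Pyrex filter), THF/H2O (4:1), rt
Reagents that add atoms: water, O
Why: photochemical Wolff rearrangement, in which loss of dinitrogen from the ring‑locked s‑cis diazo ketone with concerted 1,2‑shift of the C7–C11 bond to C6 contracts the cyclopentanone to the cyclobutane (new C6–C11 bond, retention at the migrating C11) and water traps the exocyclic ketene 24 as the C7 acid; the configuration at C6 arises on protonation, is not controlled, and is corrected in step 13.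

Step 11
Reactants: 25 (1R,2R,4R,6S,8S)-8-ethenyl-1,5,5-trimethyl-4-[(3-methylbutanoyl)oxy]-2-{[(2E)-2-methylbut-2-enoyl]oxy}bicyclo[4.1.1]octane-7-carboxylic acid; 26 2-(diethoxyphosphoryl)acetic acid
Product: 29 (1R,2R,4R,6S,8S)-7-[2-(diethoxyphosphoryl)acetyl]-8-ethenyl-1,5,5-trimethyl-4-[(3-methylbutanoyl)oxy]bicyclo[4.1.1]octan-2-yl (2E)-2-methylbut-2-enoate (both C-7 epimers; ring locants as in 25), via acid chloride 27 (not isolated), via keto acid 28 (not isolated)
Conditions: (COCl)2 (1.5 equiv), DMF (2 mol%), CH2Cl2, 0 °C → rt; concentrate; then 2-(diethoxyphosphoryl)acetic acid (2 equiv), MgCl2 (2 equiv), Et3N (4 equiv), MeCN, 0 °C → rt; 1 M HCl work-up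
Reagents that add atoms: oxalyl chloride, O=C(Cl)C(Cl)=O (chlorine of 27 only); 2-(diethoxyphosphoryl)acetic acid (26), CCOP(=O)(OCC)CC(O)=O
Why: C‑acylation of the magnesium enolate of the phosphonoacetic acid by the acid chloride (malonic half‑ester‑type acylation) with decarboxylation on acidic work‑up should give the β‑keto phosphonate and add C8 under conditions to which the two secondary esters and the vinyl group are inert; no stereocentre is fixed.

Step 12
Reactants: 29 (1R,2R,4R,6S,8S)-7-[2-(diethoxyphosphoryl)acetyl]-8-ethenyl-1,5,5-trimethyl-4-[(3-methylbutanoyl)oxy]bicyclo[4.1.1]octan-2-yl (2E)-2-methylbut-2-enoate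
Product: 30 (1R,2R,4R,6S,8S)-8-acetyl-7-[2-(diethoxyphosphoryl)acetyl]-1,5,5-trimethyl-4-[(3-methylbutanoyl)oxy]bicyclo[4.1.1]octan-2-yl (2E)-2-methylbut-2-enoate (both C-7 epimers; ring locants as in 25)
Conditions: PdCl2 (0.1 equiv), CuCl (1 equiv), O2 (1 atm), DMF/H2O (7:1), rt
Reagents that add atoms: water, O
Why: Wacker oxidation, in which Markovnikov hydroxypalladation of the terminal vinyl group and β‑hydride elimination should give the methyl ketone (C9 with its methyl) while the trisubstituted, electron‑poor tiglate double bond does not react; C10 keeps its configuration but becomes epimerisable.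

Step 13
Reactants: 30 (1R,2R,4R,6S,8S)-8-acetyl-7-[2-(diethoxyphosphoryl)acetyl]-1,5,5-trimethyl-4-[(3-methylbutanoyl)oxy]bicyclo[4.1.1]octan-2-yl (2E)-2-methylbut-2-enoate
Product: 31 (1R,2R,3R,5R,7S,8R)-2,6,6,9-tetramethyl-5-[(3-methylbutanoyl)oxy]-11-oxotricyclo[5.4.0.0(2,8)]undec-9-en-3-yl (2E)-2-methylbut-2-enoate (the target)
Conditions: K2CO3 (3 equiv), 18-crown-6 (1 equiv), toluene, 80 °C
Reagents that add atoms: none
Why: intramolecular Horner–Wadsworth–Emmons olefination, in which the phosphonate carbanion (C8) can reach the C9 ketone only when the two acyl groups are cis‑1,3 on the cyclobutane, and carbonate‑mediated epimerisation at C6 and C10 (each α to a ketone) should funnel all epimers into that isomer, whose irreversible ring closure fixes C6 and C10 as in the target and places the carbonyl at C7 and the methyl at C9 as dictated by the position of phosphorus.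

**Compound list**

1 | (4R)-4-[(tert-butyldimethylsilyl)oxy]cyclopent-2-en-1-one | O=C1C=C[C@H](O[Si](C)(C)C(C)(C)C)C1 | starting material
2 | (4R)-4-[(tert-butyldimethylsilyl)oxy]-2-iodocyclopent-2-en-1-one | O=C1C(I)=C[C@H](O[Si](C)(C)C(C)(C)C)C1 | intermediate
3 | tetramethylstannane | C[Sn](C)(C)C | starting material
4 | (4R)-4-[(tert-butyldimethylsilyl)oxy]-2-methylcyclopent-2-en-1-one | O=C1C(C)=C[C@H](O[Si](C)(C)C(C)(C)C)C1 | intermediate
5 | vinylmagnesium bromide | C=C[Mg]Br | starting material
6 | acetaldehyde | CC=O | starting material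
7 | bromomagnesium enolate of (3R,4R)-4-[(tert-butyldimethylsilyl)oxy]-3-ethenyl-2-methylcyclopentan-1-one | Br[Mg]OC1=C(C)[C@@H](C=C)[C@H](O[Si](C)(C)C(C)(C)C)C1 | intermediate (not isolated)
8 | (2S,3R,4R)-4-[(tert-butyldimethylsilyl)oxy]-3-ethenyl-2-(1-hydroxyethyl)-2-methylcyclopentan-1-one (both carbinol epimers) | O=C1[C@](C)(C(C)O)[C@@H](C=C)[C@H](O[Si](C)(C)C(C)(C)C)C1 | intermediate
9 | (2S,3R,4R)-2-acetyl-4-[(tert-butyldimethylsilyl)oxy]-3-ethenyl-2-methylcyclopentan-1-one | O=C1[C@](C)(C(C)=O)[C@@H](C=C)[C@H](O[Si](C)(C)C(C)(C)C)C1 | intermediate (not isolated)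
10 | (4S,5S)-5-acetyl-4-ethenyl-5-methylcyclopent-2-en-1-one | O=C1C=C[C@H](C=C)[C@@]1(C)C(C)=O | intermediate
11 | 2-methylpropanal (isobutyraldehyde) | CC(C)C=O | starting material
12 | 2-[(1R,2S,3S)-3-acetyl-2-ethenyl-3-methyl-4-oxocyclopentyl]-2-methylpropanal | O=C1C[C@@H](C(C)(C)C=O)[C@H](C=C)[C@@]1(C)C(C)=O | intermediate (not isolated)
13 | (1R,6R,9S)-9-ethenyl-4-hydroxy-1,5,5-trimethylbicyclo[4.2.1]nonane-2,8-dione (both C-4 epimers) | O=C1C[C@H]2C(C)(C)C(O)CC(=O)[C@]1(C)[C@H]2C=C | intermediate (not isolated)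
14 | (1R,6R,9S)-9-ethenyl-1,5,5-trimethylbicyclo[4.2.1]non-3-ene-2,8-dione | O=C1C[C@H]2C(C)(C)C=CC(=O)[C@]1(C)[C@H]2C=C | intermediate
15 | (1S,4R,6R,9S)-9-ethenyl-1,5,5-trimethyl-4-(4,4,5,5-tetramethyl-1,3,2-dioxaborolan-2-yl)bicyclo[4.2.1]nonane-2,8-dione | O=C1C[C@H]2C(C)(C)[C@H](B3OC(C)(C)C(C)(C)O3)CC(=O)[C@]1(C)[C@H]2C=C | intermediate (not isolated)
16 | (1R,4R,6R,9S)-9-ethenyl-4-hydroxy-1,5,5-trimethylbicyclo[4.2.1]nonane-2,8-dione | O=C1C[C@H]2C(C)(C)[C@H](O)CC(=O)[C@]1(C)[C@H]2C=C | intermediate
17 | 3-methylbutanal (isovaleraldehyde) | CC(C)CC=O | starting material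
18 | hemiacetal of 16 with 17, the 4-[(1-hydroxy-3-methylbutyl)oxy] derivative of 16 (present as its samarium alkoxide) | O=C1C[C@H]2C(C)(C)[C@H](OC(O)CC(C)C)CC(=O)[C@]1(C)[C@H]2C=C | intermediate (not isolated)
19 | (1S,2R,4R,6R,9S)-9-ethenyl-2-hydroxy-1,5,5-trimethyl-8-oxobicyclo[4.2.1]nonan-4-yl 3-methylbutanoate (ring locants as in 14) | O=C1C[C@H]2C(C)(C)[C@H](OC(=O)CC(C)C)C[C@@H](O)[C@]1(C)[C@H]2C=C | intermediate
20 | (2E)-2-methylbut-2-enoyl chloride (tigloyl chloride) | C/C=C(\C)C(Cl)=O | starting material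
21 | (1S,2R,4R,6R,9S)-9-ethenyl-1,5,5-trimethyl-4-[(3-methylbutanoyl)oxy]-8-oxobicyclo[4.2.1]nonan-2-yl (2E)-2-methylbut-2-enoate (ring locants as in 14) | O=C1C[C@H]2C(C)(C)[C@H](OC(=O)CC(C)C)C[C@@H](OC(=O)/C(C)=C/C)[C@]1(C)[C@H]2C=C | intermediate
22 | 7-(trifluoroacetyl) derivative of 21 (other centres as in 21) | O=C1C(C(=O)C(F)(F)F)[C@H]2C(C)(C)[C@H](OC(=O)CC(C)C)C[C@@H](OC(=O)/C(C)=C/C)[C@]1(C)[C@H]2C=C | intermediate (not isolated)
23 | (1S,2R,4R,6R,9S)-7-diazo-9-ethenyl-1,5,5-trimethyl-4-[(3-methylbutanoyl)oxy]-8-oxobicyclo[4.2.1]nonan-2-yl (2E)-2-methylbut-2-enoate (ring locants as in 14) | O=C1C(=[N+]=[N-])[C@H]2C(C)(C)[C@H](OC(=O)CC(C)C)C[C@@H](OC(=O)/C(C)=C/C)[C@]1(C)[C@H]2C=C | intermediate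
24 | 7-(oxomethylidene) analogue of 25, the exocyclic ketene on C-7 (other centres as in 25) | O=C=C1[C@H]2C(C)(C)[C@H](OC(=O)CC(C)C)C[C@@H](OC(=O)/C(C)=C/C)[C@]1(C)[C@H]2C=C | intermediate (not isolated)
25 | (1R,2R,4R,6S,8S)-8-ethenyl-1,5,5-trimethyl-4-[(3-methylbutanoyl)oxy]-2-{[(2E)-2-methylbut-2-enoyl]oxy}bicyclo[4.1.1]octane-7-carboxylic acid (both C-7 epimers) | OC(=O)C1[C@H]2C(C)(C)[C@H](OC(=O)CC(C)C)C[C@@H](OC(=O)/C(C)=C/C)[C@]1(C)[C@H]2C=C | intermediate
26 | 2-(diethoxyphosphoryl)acetic acid | CCOP(=O)(OCC)CC(O)=O | starting material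
27 | acid chloride of 25 | ClC(=O)C1[C@H]2C(C)(C)[C@H](OC(=O)CC(C)C)C[C@@H](OC(=O)/C(C)=C/C)[C@]1(C)[C@H]2C=C | intermediate (not isolated)
28 | 2-(diethoxyphosphoryl)-3-oxopropanoic acid carrying the bicyclic residue of 25 on C-3 | CCOP(=O)(OCC)C(C(O)=O)C(=O)C1[C@H]2C(C)(C)[C@H](OC(=O)CC(C)C)C[C@@H](OC(=O)/C(C)=C/C)[C@]1(C)[C@H]2C=C | intermediate (not isolated)
29 | (1R,2R,4R,6S,8S)-7-[2-(diethoxyphosphoryl)acetyl]-8-ethenyl-1,5,5-trimethyl-4-[(3-methylbutanoyl)oxy]bicyclo[4.1.1]octan-2-yl (2E)-2-methylbut-2-enoate (both C-7 epimers; ring locants as in 25) | CCOP(=O)(OCC)CC(=O)C1[C@H]2C(C)(C)[C@H](OC(=O)CC(C)C)C[C@@H](OC(=O)/C(C)=C/C)[C@]1(C)[C@H]2C=C | intermediate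
30 | (1R,2R,4R,6S,8S)-8-acetyl-7-[2-(diethoxyphosphoryl)acetyl]-1,5,5-trimethyl-4-[(3-methylbutanoyl)oxy]bicyclo[4.1.1]octan-2-yl (2E)-2-methylbut-2-enoate (both C-7 epimers; ring locants as in 25) | CCOP(=O)(OCC)CC(=O)C1[C@H]2C(C)(C)[C@H](OC(=O)CC(C)C)C[C@@H](OC(=O)/C(C)=C/C)[C@]1(C)[C@H]2C(C)=O | intermediate
31 | (1R,2R,3R,5R,7S,8R)-2,6,6,9-tetramethyl-5-[(3-methylbutanoyl)oxy]-11-oxotricyclo[5.4.0.0(2,8)]undec-9-en-3-yl (2E)-2-methylbut-2-enoate | C/C=C(\C)C(=O)O[C@@H]1C[C@@H](OC(=O)CC(C)C)C(C)(C)[C@@H]2[C@H]3C(=O)C=C(C)[C@@H]2[C@]31C | target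

**Summary and risks**

Total step count: 13. Longest linear sequence: 13 steps (1 to 31).

The three steps most likely to fail, each with a fallback:

First, step 5 (the proposed new method). The seven‑membered aldol closure may be slower than intermolecular aldol reactions of the keto aldehyde. The amine may cleave the non‑enolisable 1,3‑diketone by retro‑Claisen attack. γ‑Deprotonation through a dienamine may scramble C10. The fallback uses two separate, known reactions. It sets out from 10: Mukaiyama–Michael addition of commercial 2‑methyl‑1‑(trimethylsilyloxy)prop‑1‑ene (catalytic Me3SiOTf, CH2Cl2, −78 °C) gives the trimethylsilyl enol ether of the Michael adduct F1. Mild acidic work‑up gives keto aldehyde 12, which is isolated. Acid‑catalysed aldol condensation (TsOH, benzene, reflux with water removal) then closes the ring and comes back to the route at 14.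

Second, step 7. Hydride transfer may be slow because the ring restricts the six‑membered transition state. A second Tishchenko event from the new O1 alkoxide may reduce the C7 ketone. The isovalerate may migrate from O3 to O1. The fallback sets out from 16: hydroxyl‑directed 1,3‑anti reduction with Me4NBH(OAc)3 (one hydride equivalent, AcOH/MeCN, −30 °C) gives the anti diol F2. Its exo C3 hydroxyl is less shielded than the C1 hydroxyl next to the quaternary bridgehead and is acylated selectively with one equivalent of 3‑methylbutanoic anhydride (2,4,6‑collidine, catalytic DMAP, −40 °C). This comes back to the route at 19.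

Third, step 13. Epimerisation at C6 and C10 may be too slow to feed the cis isomer. Strain in the forming bicyclo[3.1.1]heptenone may also stall the olefination, so that intermolecular condensation competes. The fallback sets out from 25 and replaces steps 11 to 13. The acid chloride 27, made as in step 11, is treated with Me2CuLi at −78 °C to give the methyl ketone F3. Its kinetic trimethylsilyl enol ether F4 (LiN(SiMe3)2, Me3SiCl, THF, −78 °C) is cyclised onto the vinyl group with Pd(OAc)2 in MeCN (Saegusa–Ito‑type oxidative cyclisation: attack at the internal vinyl carbon, β‑hydride elimination, migration of the exocyclic double bond into conjugation). This comes back to the route at 31. The C6 epimer of F3 that cannot cyclise is equilibrated with DBU and recycled.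

**Further compounds**

F1 | step 5 | trimethylsilyl enol ether of keto aldehyde 12 (silyloxy on the former ring carbonyl carbon, ring double bond towards the former α-CH2; other centres as in 12) | C[Si](C)(C)OC1=C[C@@H](C(C)(C)C=O)[C@H](C=C)[C@@]1(C)C(C)=O
F2 | step 7 | (1S,2R,4R,6R,9S)-9-ethenyl-2,4-dihydroxy-1,5,5-trimethylbicyclo[4.2.1]nonan-8-one (ring locants as in 14) | O=C1C[C@H]2C(C)(C)[C@H](O)C[C@@H](O)[C@]1(C)[C@H]2C=C
F3 | step 13 | (1R,2R,4R,6S,8S)-7-acetyl-8-ethenyl-1,5,5-trimethyl-4-[(3-methylbutanoyl)oxy]bicyclo[4.1.1]octan-2-yl (2E)-2-methylbut-2-enoate (both C-7 epimers; ring locants as in 25) | CC(=O)C1[C@H]2C(C)(C)[C@H](OC(=O)CC(C)C)C[C@@H](OC(=O)/C(C)=C/C)[C@]1(C)[C@H]2C=C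
F4 | step 13 | trimethylsilyl enol ether of F3, with a 1-[(trimethylsilyl)oxy]ethenyl group on C-7 | C=C(O[Si](C)(C)C)C1[C@H]2C(C)(C)[C@H](OC(=O)CC(C)C)C[C@@H](OC(=O)/C(C)=C/C)[C@]1(C)[C@H]2C=C
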